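## Retrosynthetic overview

- **Feature.** Ring B (the benzene ring) is hexasubstituted. Oxygen on C2', C4' and C6' alternates with three different carbon groups: pyronylmethyl on C1', prenyl on C3', isobutyryl on C5'. The ring is read as three C–C(O) pairs: one ketene (C1'–C6') and two ynol ethers (C3'–C2' and C5'–C4').
- **Key disconnection.** Ring B comes from a 3-siloxycyclobutenone (C1', C2', C3', C6') and a siloxyalkyne carrying the ketal-masked isobutyryl group (C4', C5'). The vinylketene benzannulation forms C5'–C6', C3'–C4' and C1'–C6'.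
- **Cyclobutenone.** It comes from a [2+2] addition of the pyronylmethylketene (from the 3-pyronylpropanoic acid) to the prenyl siloxyalkyne. Both siloxyalkynes are O-silylated lithium ynolates, made by acetylide oxidation (prenyl) and ester homologation (ketal).
- **Ring order.** Pyrone ring A is made first (silyl enol ether of 3-pentanone plus malonyl dichloride), then the temporary four-membered ring C, then benzene ring B.
- **End game.** Acid comes first, removing the ketal and MOM while both oxygens next to the prenyl group are still silylated. Fluoride comes last.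

Key step: step 11

Remark: the target has no stereocentre and is drawn as its 4-hydroxy-2-pyrone tautomer. The stereocentres of 17, 24 and 26 are racemic and vanish on aromatisation.

## Route

Step 1
Reactants: 1 3-pentanone
Product: 2 3-(trimethylsilyloxy)pent-2-ene (E/Z mixture)
Conditions: TMSOTf, Et3N, CH2Cl2, 0 °C
Reagents that add atoms: trimethylsilyl triflate, C[Si](C)(C)OS(=O)(=O)C(F)(F)F
Why: Soft enolisation and O-silylation (silyl enol ether formation) of a symmetrical ketone, so there is no regiochemical choice and the E/Z composition is irrelevant because both isomers lead to the same pyrone.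

Step 2
Reactants: 2 3-(trimethylsilyloxy)pent-2-ene; 3 malonyl dichloride
Product: 4 6-ethyl-4-hydroxy-5-methyl-2H-pyran-2-one
Conditions: Et2O, −78 → 23 °C
Reagents that add atoms: none
Why: Pyrone synthesis by double acylation, in which the enol ether carbon is C-acylated by one COCl group, the ketone enol closes on the second COCl (lactonisation to six-membered ring A) and the 2,4-dione enolises, which fixes methyl on C5 and ethyl on C6 and leaves C3 free.

Step 3
Reactants: 4 6-ethyl-4-hydroxy-5-methyl-2H-pyran-2-one; 5 benzyl acrylate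
Product: 6 benzyl 3-(6-ethyl-4-hydroxy-5-methyl-2-oxo-2H-pyran-3-yl)propanoate
Conditions: DBU (0.2 equiv), BHT (trace), MeCN, 60 °C
Reagents that add atoms: none
Why: Michael addition of the pyronate, a cyclic 1,3-dicarbonyl-type nucleophile, through its only free carbon C3; O-addition is reversible and the C-adduct, which regains the acidic enol, should be the thermodynamic product.

Step 4
Reactants: 6 benzyl 3-(6-ethyl-4-hydroxy-5-methyl-2-oxo-2H-pyran-3-yl)propanoate
Product: 7 benzyl 3-[6-ethyl-4-(methoxymethoxy)-5-methyl-2-oxo-2H-pyran-3-yl]propanoate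
Conditions: MOMCl, i-Pr2NEt, CH2Cl2, 0 → 23 °C
Reagents that add atoms: chloromethyl methyl ether, COCCl
Why: MOM ether formation by O-alkylation of the vinylogous acid with a hard electrophile; C3 is now substituted so C-alkylation is disfavoured, and the 4-OH must be masked before an acid chloride and a ketene are generated in the same molecule.

Step 5
Reactants: 7 benzyl 3-[6-ethyl-4-(methoxymethoxy)-5-methyl-2-oxo-2H-pyran-3-yl]propanoate
Product: 8 3-[6-ethyl-4-(methoxymethoxy)-5-methyl-2-oxo-2H-pyran-3-yl]propanoic acid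
Conditions: H2 (1 atm), 10% Pd/C, EtOAc, 23 °C
Reagents that add atoms: none
Why: Hydrogenolysis of the benzyl ester under neutral conditions spares the base-sensitive lactone and the acid-sensitive MOM ether, and the fully substituted pyrone double bonds are reduced far more slowly than the O–benzyl bond is cleaved.

Step 6
Reactants: 9 prenyl bromide (1-bromo-3-methylbut-2-ene); 10 ethynylmagnesium bromide
Product: 11 5-methylhex-4-en-1-yne
Conditions: CuCl (5 mol%), THF, 0 → 40 °C; distillation
Reagents that add atoms: none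
Why: Copper-catalysed coupling of an alkynyl Grignard reagent with an allylic bromide, which should take place at the unhindered primary carbon and give the skipped 1,4-enyne with the prenyl unit intact.

Step 7
Reactants: 11 5-methylhex-4-en-1-yne
Product: 14 triisopropyl[(5-methylhex-4-en-1-yn-1-yl)oxy]silane, via lithium acetylide 12 (not isolated), via lithium ynolate 13 (not isolated)
Conditions: n-BuLi, THF, −78 °C; t-BuOOLi (from t-BuOOH and LiHMDS, THF, −78 °C), −78 → 0 °C; TIPSOTf, −78 → 0 °C
Reagents that add atoms: tert-butyl hydroperoxide, CC(C)(C)OO; triisopropylsilyl triflate, CC(C)[Si](OS(=O)(=O)C(F)(F)F)(C(C)C)C(C)C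
Why: Oxygenation of a lithium acetylide with lithium tert-butyl peroxide gives the ynolate and the bulky silyl triflate traps it on oxygen (siloxyalkyne synthesis); this keeps exactly one CH2 between triple bond and olefin, whereas ynolate formation from the Claisen-derived 5-methylhex-4-enoate would give a homoprenyl chain and the β,γ-unsaturated 4-methylpent-3-enoate would risk enolisation.

Step 8
Reactants: 8 3-[6-ethyl-4-(methoxymethoxy)-5-methyl-2-oxo-2H-pyran-3-yl]propanoic acid; 14 triisopropyl[(5-methylhex-4-en-1-yn-1-yl)oxy]silane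
Product: 17 rac-4-{[6-ethyl-4-(methoxymethoxy)-5-methyl-2-oxo-2H-pyran-3-yl]methyl}-2-(3-methylbut-2-en-1-yl)-3-(triisopropylsilyloxy)cyclobut-2-en-1-one, via acid chloride 15 (not isolated), via pyronylmethylketene 16 (not isolated)
Conditions: 1-chloro-N,N,2-trimethylprop-1-en-1-amine, CH2Cl2, 0 °C; then slow addition (syringe pump) to 14 (1.5 equiv), Et3N, CH2Cl2, 23–40 °C
Reagents that add atoms: none
Why: The neutral α-chloroenamine gives the acid chloride without HCl, slow dehydrochlorination keeps the aldoketene dilute, and the known ketene–siloxyalkyne [2+2] cycloaddition joins the alkyne carbon β to oxygen (the prenyl-bearing one) to the ketene carbonyl carbon, so prenyl ends on C2, OTIPS on C3 and the pyronylmethyl group on the racemic C4.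

Step 9
Reactants: 18 ethyl 3-methyl-2-oxobutanoate
Product: 19 ethyl 2-isopropyl-1,3-dioxolane-2-carboxylate
Conditions: TMSOCH2CH2OTMS, TMSOTf (5 mol%), CH2Cl2, −78 → 23 °C; pyridine quench
Reagents that add atoms: 1,2-bis(trimethylsilyloxy)ethane, C[Si](C)(C)OCCO[Si](C)(C)C
Why: Noyori ketalisation under aprotic conditions, driven by irreversible formation of the disiloxane, should overcome the hindered and deactivated α-keto ester carbonyl without the transesterification that free glycol would cause.

Step 10
Reactants: 19 ethyl 2-isopropyl-1,3-dioxolane-2-carboxylate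
Product: 22 triisopropyl{[(2-isopropyl-1,3-dioxolan-2-yl)ethynyl]oxy}silane, via dibromoketone enolate 20 (not isolated), via lithium ynolate 21 (not isolated)
Conditions: CH2Br2, LiTMP, THF, −78 °C; 19; LiHMDS, −78 °C; n-BuLi, −78 → 0 °C; TIPSCl, −78 → 23 °C; chromatography on Et3N-deactivated silica
Reagents that add atoms: dibromomethane, BrCBr; triisopropylsilyl chloride, CC(C)[Si](Cl)(C(C)C)C(C)C
Why: Kowalski ester homologation stopped at the ynolate: LiCHBr2 adds to the non-enolisable ester, enolate 20 undergoes bromine–lithium exchange and a 1,2-shift of the ketal carbon with loss of LiBr, and TIPSCl silylates ynolate 21 on oxygen without the Lewis acidity that would ionise the propargylic ketal.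

Step 11
Reactants: 17 rac-4-{[6-ethyl-4-(methoxymethoxy)-5-methyl-2-oxo-2H-pyran-3-yl]methyl}-2-(3-methylbut-2-en-1-yl)-3-(triisopropylsilyloxy)cyclobut-2-en-1-one; 22 triisopropyl{[(2-isopropyl-1,3-dioxolan-2-yl)ethynyl]oxy}silane
Product: 27 6-ethyl-3-{[6-hydroxy-5-(2-isopropyl-1,3-dioxolan-2-yl)-3-(3-methylbut-2-en-1-yl)-2,4-bis(triisopropylsilyloxy)phenyl]methyl}-4-(methoxymethoxy)-5-methyl-2H-pyran-2-one, via siloxy vinylketene 23 (not isolated), via 4-vinylcyclobutenone 24 (not isolated), via dienylketene 25 (not isolated), via cyclohexa-2,4-dienone 26 (not isolated)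
Conditions: 22 (2 equiv), toluene (0.5 M), base-washed sealed tube, 110 °C, then 150 °C
Reagents that add atoms: none
Why: Proposed new method: heating opens 17 by conrotatory 4π cleavage of C1'–C6' (the pyronylmethyl group turning outward) to vinylketene 23, the ketal-bearing carbon of 22 (β to oxygen) attacks the sp ketene carbon, and the [2+2] addition (C5'–C6' and C3'–C4') gives 24, whose 4π opening (C3'–C6' breaks) gives dienylketene 25. Ring B is then closed by disrotatory 6π electrocyclisation (C1'–C6') to dienone 26, and tautomerisation with loss of the C1' hydrogen gives phenol 27. The closest known reaction type is the Danheiser benzannulation of cyclobutenones with siloxyalkynes to resorcinol monosilyl ethers; not yet shown is a 3-siloxy-2,4-dialkylcyclobutenone as the vinylketene source combined with an ynol ether bearing a quaternary carbon, which would give a hexasubstituted phloroglucinol. No stereocentre remains, since C4 of 17, the quaternary carbon of 24 and C1' of 26 are racemic and all become sp2. The step needs regioselectivity, secured by the polarisation of the ynol ether (which also puts the bulky ketal carbon on the unhindered sp carbon and not on the fully substituted ketene terminus), and chemoselectivity for the ketene over ring A, secured because the tetrasubstituted 4-alkoxypyrone is a poor Diels–Alder diene for an electron-rich alkyne. The excess of 22 should keep 23 from dimerising or acylating the hindered phenol of 27.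

Step 12
Reactants: 27 the benzannulation product
Product: 28 6-ethyl-4-hydroxy-3-{[6-hydroxy-5-isobutyryl-3-(3-methylbut-2-en-1-yl)-2,4-bis(triisopropylsilyloxy)phenyl]methyl}-5-methyl-2H-pyran-2-one
Conditions: 1 M aq HCl, THF–MeOH, 23 °C
Reagents that add atoms: water, O
Why: Acid-catalysed acetal hydrolysis: the ketal on the electron-rich ring and the MOM ether of the vinylogous acid are both very labile, aryl TIPS ethers survive dilute acid, and because both oxygens next to the prenyl group (C2' and C4') are still silylated the olefin cannot close to a chroman.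

Step 13
Reactants: 28 the bis(triisopropylsilyl) ether
Product: 29 6-ethyl-4-hydroxy-5-methyl-3-{[2,4,6-trihydroxy-3-isobutyryl-5-(3-methylbut-2-en-1-yl)phenyl]methyl}-2H-pyran-2-one (target)
Conditions: TBAF (2.2 equiv), AcOH (2.5 equiv), THF, 0 °C; pH 4–5 buffer work-up
Reagents that add atoms: none
Why: Fluoride-induced cleavage of the two aryl silyl ethers, buffered with acetic acid so that the phenoxides are protonated at once and the methylene bridge is not broken by base-induced loss of the pyronate.

## Compound list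

1 | 3-pentanone | CCC(=O)CC | starting material
2 | 3-(trimethylsilyloxy)pent-2-ene (E/Z mixture) | CC=C(CC)O[Si](C)(C)C | intermediate
3 | malonyl dichloride | O=C(Cl)CC(Cl)=O | starting material
4 | 6-ethyl-4-hydroxy-5-methyl-2H-pyran-2-one | CCc1oc(=O)cc(O)c1C | intermediate
5 | benzyl acrylate | C=CC(=O)OCc1ccccc1 | starting material
6 | benzyl 3-(6-ethyl-4-hydroxy-5-methyl-2-oxo-2H-pyran-3-yl)propanoate | CCc1oc(=O)c(CCC(=O)OCc2ccccc2)c(O)c1C | intermediate
7 | benzyl 3-[6-ethyl-4-(methoxymethoxy)-5-methyl-2-oxo-2H-pyran-3-yl]propanoate | CCc1oc(=O)c(CCC(=O)OCc2ccccc2)c(OCOC)c1C | intermediate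
8 | 3-[6-ethyl-4-(methoxymethoxy)-5-methyl-2-oxo-2H-pyran-3-yl]propanoic acid | CCc1oc(=O)c(CCC(=O)O)c(OCOC)c1C | intermediate
9 | prenyl bromide | CC(C)=CCBr | starting material
10 | ethynylmagnesium bromide | C#C[Mg]Br | starting material
11 | 5-methylhex-4-en-1-yne | C#CCC=C(C)C | intermediate
12 | (5-methylhex-4-en-1-yn-1-yl)lithium (not isolated) | [Li]C#CCC=C(C)C | intermediate
13 | lithium 5-methylhex-4-en-1-yn-1-olate (not isolated) | [Li+].[O-]C#CCC=C(C)C | intermediate
14 | triisopropyl[(5-methylhex-4-en-1-yn-1-yl)oxy]silane | CC(C)=CCC#CO[Si](C(C)C)(C(C)C)C(C)C | intermediate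
15 | 3-[6-ethyl-4-(methoxymethoxy)-5-methyl-2-oxo-2H-pyran-3-yl]propanoyl chloride (not isolated) | CCc1oc(=O)c(CCC(=O)Cl)c(OCOC)c1C | intermediate
16 | 3-[6-ethyl-4-(methoxymethoxy)-5-methyl-2-oxo-2H-pyran-3-yl]prop-1-en-1-one, the aldoketene (not isolated) | CCc1oc(=O)c(CC=C=O)c(OCOC)c1C | intermediate
17 | rac-4-{[6-ethyl-4-(methoxymethoxy)-5-methyl-2-oxo-2H-pyran-3-yl]methyl}-2-(3-methylbut-2-en-1-yl)-3-(triisopropylsilyloxy)cyclobut-2-en-1-one | O=C1C(CC=C(C)C)=C(O[Si](C(C)C)(C(C)C)C(C)C)C1Cc1c(OCOC)c(C)c(CC)oc1=O | intermediate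
18 | ethyl 3-methyl-2-oxobutanoate | CCOC(=O)C(=O)C(C)C | starting material
19 | ethyl 2-isopropyl-1,3-dioxolane-2-carboxylate | CCOC(=O)C1(C(C)C)OCCO1 | intermediate
20 | lithium 2,2-dibromo-1-(2-isopropyl-1,3-dioxolan-2-yl)ethen-1-olate (not isolated) | [Li+].[O-]C(=C(Br)Br)C1(C(C)C)OCCO1 | intermediate
21 | lithium (2-isopropyl-1,3-dioxolan-2-yl)ethynolate (not isolated) | [Li+].[O-]C#CC1(C(C)C)OCCO1 | intermediate
22 | triisopropyl{[(2-isopropyl-1,3-dioxolan-2-yl)ethynyl]oxy}silane | CC(C)C1(C#CO[Si](C(C)C)(C(C)C)C(C)C)OCCO1 | intermediate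
23 | siloxy vinylketene from 4π opening of 17, pyronylmethyl trans to the ketene carbon (not isolated) | O=C=C(CC=C(C)C)/C(O[Si](C(C)C)(C(C)C)C(C)C)=C/Cc1c(OCOC)c(C)c(CC)oc1=O | intermediate
24 | racemic 2-(ketal)-3-siloxy-4-prenyl-4-(siloxyvinyl)cyclobutenone (not isolated) | O=C1C(C2(C(C)C)OCCO2)=C(O[Si](C(C)C)(C(C)C)C(C)C)C1(CC=C(C)C)/C(O[Si](C(C)C)(C(C)C)C(C)C)=C/Cc1c(OCOC)c(C)c(CC)oc1=O | intermediate
25 | dienylketene, ketene and siloxyvinyl groups cis on the central double bond (not isolated) | O=C=C(C1(C(C)C)OCCO1)/C(O[Si](C(C)C)(C(C)C)C(C)C)=C(CC=C(C)C)\C(O[Si](C(C)C)(C(C)C)C(C)C)=C\Cc1c(OCOC)c(C)c(CC)oc1=O | intermediate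
26 | racemic cyclohexa-2,4-dienone from 6π closure (not isolated) | O=C1C(C2(C(C)C)OCCO2)=C(O[Si](C(C)C)(C(C)C)C(C)C)C(CC=C(C)C)=C(O[Si](C(C)C)(C(C)C)C(C)C)C1Cc1c(OCOC)c(C)c(CC)oc1=O | intermediate
27 | 6-ethyl-3-{[6-hydroxy-5-(2-isopropyl-1,3-dioxolan-2-yl)-3-(3-methylbut-2-en-1-yl)-2,4-bis(triisopropylsilyloxy)phenyl]methyl}-4-(methoxymethoxy)-5-methyl-2H-pyran-2-one | CCc1oc(=O)c(Cc2c(O)c(C3(C(C)C)OCCO3)c(O[Si](C(C)C)(C(C)C)C(C)C)c(CC=C(C)C)c2O[Si](C(C)C)(C(C)C)C(C)C)c(OCOC)c1C | intermediate
28 | 6-ethyl-4-hydroxy-3-{[6-hydroxy-5-isobutyryl-3-(3-methylbut-2-en-1-yl)-2,4-bis(triisopropylsilyloxy)phenyl]methyl}-5-methyl-2H-pyran-2-one | CCc1oc(=O)c(Cc2c(O)c(C(=O)C(C)C)c(O[Si](C(C)C)(C(C)C)C(C)C)c(CC=C(C)C)c2O[Si](C(C)C)(C(C)C)C(C)C)c(O)c1C | intermediate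
29 | 6-ethyl-4-hydroxy-5-methyl-3-{[2,4,6-trihydroxy-3-isobutyryl-5-(3-methylbut-2-en-1-yl)phenyl]methyl}-2H-pyran-2-one | CCc1oc(=O)c(Cc2c(O)c(CC=C(C)C)c(O)c(C(=O)C(C)C)c2O)c(O)c1C | target

## Step count

- Total step count: 13.
- Longest linear sequence: 9 (steps 1, 2, 3, 4, 5, 8, 11, 12, 13).

## Steps most likely to fail

**1. Step 11 (Proposed new method).**
- What may go wrong:
  - The vinylogous-ester stabilisation of the 3-siloxycyclobutenone may push the ring opening to temperatures at which the ynol ether or the ketal degrades.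
  - The [2+2] addition that creates a fully substituted carbon between two TIPS ethers may be too slow. The vinylketene would then be lost by dimerisation or by acylating the phenol formed.
- Fallback: it sets out from 4 and 9, comes back at 29, and gives up the ring construction for known methylene-bridge chemistry. Phloroglucinol is acylated with isobutyryl chloride and AlCl3 (Friedel–Crafts acylation) to 2-methyl-1-(2,4,6-trihydroxyphenyl)propan-1-one F1. This is C-prenylated once with 9 in cold aqueous KOH to 2-methyl-1-[2,4,6-trihydroxy-3-(3-methylbut-2-en-1-yl)phenyl]propan-1-one F2. Separately, 4 is aminomethylated at C3 with dimethylmethyleneammonium iodide (Mannich reaction) to 3-[(dimethylamino)methyl]-6-ethyl-4-hydroxy-5-methyl-2H-pyran-2-one F3. Warming F3 with F2 expels dimethylamine to give 6-ethyl-5-methyl-3-methylidenepyran-2,4-dione F4. The only free ring carbon of F2 adds to F4 in conjugate fashion and gives 29.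

**2. Step 8.**
- What may go wrong:
  - The aldoketene may dimerise, or be consumed through acylammonium species, faster than it adds the ynol ether.
  - In the acid chloride the O4 acetal oxygen may attack the acyl group (six-membered enol lactone) with loss of the MOM group.
- Fallback: it sets out from 4, comes back at ketene 16 and so at 17, and generates the ketene without base or ammonium salt. Pyrone 4 undergoes three-component reductive alkylation with benzyl glyoxylate and Hantzsch ester (L-proline catalysis) to benzyl 2-(6-ethyl-4-hydroxy-5-methyl-2-oxo-2H-pyran-3-yl)acetate F5. MOMCl and i-Pr2NEt give benzyl 2-[6-ethyl-4-(methoxymethoxy)-5-methyl-2-oxo-2H-pyran-3-yl]acetate F6. Hydrogenolysis over Pd/C gives 2-[6-ethyl-4-(methoxymethoxy)-5-methyl-2-oxo-2H-pyran-3-yl]acetic acid F7. The α-chloroenamine converts it into 2-[6-ethyl-4-(methoxymethoxy)-5-methyl-2-oxo-2H-pyran-3-yl]acetyl chloride F8. Excess diazomethane then gives 3-(3-diazo-2-oxopropyl)-6-ethyl-4-(methoxymethoxy)-5-methyl-2H-pyran-2-one F9. Irradiation at 365 nm, where the diazoketone absorbs but the alkoxypyrone does not, in the presence of 14 triggers a Wolff rearrangement. The pyronylmethyl group migrates to give 16 at low stationary concentration, and 14 traps it to 17.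

**3. Step 10.**
- What may go wrong:
  - LiCHBr2 may add too slowly to the hindered ester.
  - The tertiary ketal carbon may be reluctant to migrate, so the carbenoid would decompose before the ynolate forms.
- Fallback: it sets out from 19, comes back at ynolate 21, and needs no migration. DIBAL-H at −78 °C reduces 19 to 2-isopropyl-1,3-dioxolane-2-carbaldehyde F10. The Ohira–Bestmann reagent with K2CO3 in MeOH converts this non-enolisable aldehyde into 2-ethynyl-2-isopropyl-1,3-dioxolane F11. n-BuLi gives [(2-isopropyl-1,3-dioxolan-2-yl)ethynyl]lithium F12. Lithium tert-butyl peroxide oxidises F12 to 21 as in step 7, and TIPSCl then gives 22.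

## Further compounds

F1 | step 11 | 2-methyl-1-(2,4,6-trihydroxyphenyl)propan-1-one | CC(C)C(=O)c1c(O)cc(O)cc1O
F2 | step 11 | 2-methyl-1-[2,4,6-trihydroxy-3-(3-methylbut-2-en-1-yl)phenyl]propan-1-one | CC(C)C(=O)c1c(O)cc(O)c(CC=C(C)C)c1O
F3 | step 11 | 3-[(dimethylamino)methyl]-6-ethyl-4-hydroxy-5-methyl-2H-pyran-2-one | CCc1oc(=O)c(CN(C)C)c(O)c1C
F4 | step 11 | 6-ethyl-5-methyl-3-methylidenepyran-2,4-dione | CCC1=C(C)C(=O)C(=C)C(=O)O1
F5 | step 8 | benzyl 2-(6-ethyl-4-hydroxy-5-methyl-2-oxo-2H-pyran-3-yl)acetate | CCc1oc(=O)c(CC(=O)OCc2ccccc2)c(O)c1C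
F6 | step 8 | benzyl 2-[6-ethyl-4-(methoxymethoxy)-5-methyl-2-oxo-2H-pyran-3-yl]acetate | CCc1oc(=O)c(CC(=O)OCc2ccccc2)c(OCOC)c1C
F7 | step 8 | 2-[6-ethyl-4-(methoxymethoxy)-5-methyl-2-oxo-2H-pyran-3-yl]acetic acid | CCc1oc(=O)c(CC(=O)O)c(OCOC)c1C
F8 | step 8 | 2-[6-ethyl-4-(methoxymethoxy)-5-methyl-2-oxo-2H-pyran-3-yl]acetyl chloride | CCc1oc(=O)c(CC(=O)Cl)c(OCOC)c1C
F9 | step 8 | 3-(3-diazo-2-oxopropyl)-6-ethyl-4-(methoxymethoxy)-5-methyl-2H-pyran-2-one | CCc1oc(=O)c(CC(=O)C=[N+]=[N-])c(OCOC)c1C
F10 | step 10 | 2-isopropyl-1,3-dioxolane-2-carbaldehyde | CC(C)C1(C=O)OCCO1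
F11 | step 10 | 2-ethynyl-2-isopropyl-1,3-dioxolane | CC(C)C1(C#C)OCCO1
F12 | step 10 | [(2-isopropyl-1,3-dioxolan-2-yl)ethynyl]lithium | [Li]C#CC1(C(C)C)OCCO1
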